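**Retrosynthetic overview**

- Rings: A is the central tetrasubstituted ring, B the 2-hydroxyphenyl ring, C the 4-hydroxyphenyl ring. All three are bought as benzene rings. The only ring made on the route is a temporary furan fused to ring B, closed in step 5 and opened again in step 6.
- Last disconnection: the target is the exhaustive hydrogenation product of a bis-O-benzyl 2-arylbenzofuran. One operation saturates C2=C3 and cleaves the benzylic C2–O bond and both benzyl ethers.
- Key disconnection: benzofuran C3–C3a, the bond between the bridge CH2 next to ring B and the ring-B carbon ortho to oxygen. It is made from a ring-A methyl ketone and O-phenylhydroxylamine by one-pot condensation, [3,3] shift and cyclisation, which unites two donor carbons (ketone α-carbon, phenol ortho carbon) at the expense of the N–O bond.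
- Enabling feature: in ring B the carbon bearing OH is the direct neighbour of the carbon bearing the ethano bridge. The phenol O, these two ring-B carbons and the two bridge carbons are therefore the atoms O1, C7a, C3a, C3, C2 of a benzofuran, and the bridge carbon on ring A can be carried as a carbonyl carbon whose only enolisable neighbour is the carbon to be bonded.
- The ketone comes from 2'-hydroxy-3'-methoxyacetophenone, whose contiguous acetyl/OH/OMe triad already encodes ring A. The sequence is para-hydroxylation, selective O-benzylation, triflation of the chelated OH, and Negishi benzylation at that carbon.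

Key step: step 5

Remark: the target has no stereocentre; C2 of the two transient 2,3-dihydrobenzofurans is racemic and is erased in the same flask, and the C=N geometry of the oxime ether is irrelevant because it reacts through its ene-hydroxylamine tautomer.

**Step 1**
Reactants: 1 1-(2-hydroxy-3-methoxyphenyl)ethan-1-one
Product: 3 1-(2,5-dihydroxy-3-methoxyphenyl)ethan-1-one, via aryl sulfate 2 (not isolated)
Conditions: K2S2O8, aq NaOH, 0 °C to rt; then aq HCl, 90 °C
Reagents that add atoms: potassium peroxodisulfate, [K+].[K+].[O-]S(=O)(=O)OOS(=O)(=O)[O-]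
Why: Elbs persulfate oxidation, in which the phenolate of 1 attacks the peroxide oxygen through its para carbon because both ortho positions are occupied (acetyl, methoxy), the sulfate ester 2 shields the new oxygen from over-oxidation, and acid hydrolysis should release the hydroquinone with the new OH para to the carbon that later carries the benzyl group.

**Step 2**
Reactants: 3 1-(2,5-dihydroxy-3-methoxyphenyl)ethan-1-one
Product: 4 1-[5-(benzyloxy)-2-hydroxy-3-methoxyphenyl]ethan-1-one
Conditions: BnBr (1 equiv), K2CO3, acetone, reflux, under Ar
Reagents that add atoms: benzyl bromide, BrCc1ccccc1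
Why: Williamson ether synthesis that should be selective for the free 5-OH, because the 2-OH is tied up in a hydrogen bond to the acetyl oxygen and is flanked on both sides.

**Step 3**
Reactants: 4 1-[5-(benzyloxy)-2-hydroxy-3-methoxyphenyl]ethan-1-one
Product: 5 2-acetyl-4-(benzyloxy)-6-methoxyphenyl trifluoromethanesulfonate
Conditions: Tf2O, pyridine, CH2Cl2, 0 °C
Reagents that add atoms: trifluoromethanesulfonic anhydride, O=S(=O)(OS(=O)(=O)C(F)(F)F)C(F)(F)F
Why: O-sulfonylation of a phenol, which turns the remaining OH into a cross-coupling leaving group exactly at the carbon between acetyl and methoxy, so the regiochemistry of ring A is fixed by the starting material and not by a substitution reaction.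

**Step 4**
Reactants: 5 2-acetyl-4-(benzyloxy)-6-methoxyphenyl trifluoromethanesulfonate; 6 1-(benzyloxy)-4-(chloromethyl)benzene
Product: 8 1-[5-(benzyloxy)-2-[4-(benzyloxy)benzyl]-3-methoxyphenyl]ethan-1-one, via benzylzinc chloride 7 (not isolated)
Conditions: 6, Zn dust, LiCl, THF, rt; then 5, Pd(OAc)2 (cat.), SPhos (cat.), THF, rt to 50 °C
Reagents that add atoms: none
Why: Negishi coupling, in which LiCl-assisted zinc insertion gives a benzylic zinc reagent that neither adds to nor enolises the methyl ketone, the ortho acetyl group speeds oxidative addition into the hindered C–OTf bond, and the bulky biarylphosphine is suited to di-ortho-substituted electrophiles.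

**Step 5**
Reactants: 8 1-[5-(benzyloxy)-2-[4-(benzyloxy)benzyl]-3-methoxyphenyl]ethan-1-one; 9 O-phenylhydroxylamine hydrochloride
Product: 13 2-{5-(benzyloxy)-2-[4-(benzyloxy)benzyl]-3-methoxyphenyl}-1-benzofuran, via oxime ether 10 (not isolated), via hydroxybenzyl ketimine 11 (not isolated), via aminodihydrobenzofuran 12 (not isolated)
Conditions: THF, rt; then MsOH (2 equiv), 60 °C
Reagents that add atoms: none
Why: The nitrogen of 9 condenses with the acetyl C=O of 8 to give O-phenyl oxime ether 10; its N-protonated ene-hydroxylamine tautomer, whose C=C can form only toward the former methyl group because the other side of the C=N is ring A, undergoes a [3,3]-sigmatropic shift in which the weak N–O bond breaks while that CH2 carbon bonds to an ortho carbon of the O-phenyl ring, and tautomerisation of the resulting dienone restores ring B as the phenol of ketimine 11. The closest known reaction type is the acid-promoted rearrangement of O-aryl oxime ethers to benzofurans, the oxygen counterpart of the Fischer indole synthesis, which is established as a one-pot process from O-arylhydroxylamine salts plus ketones and for aryl methyl ketones leading to 2-arylbenzofurans. The step joins two carbons of like polarity, the α-carbon of a ketone and the ortho carbon of a phenol, both donors, with the N–O bond acting as built-in two-electron oxidant, so an unfunctionalised C–H of ring B is used and neither halogen nor metal is needed. The furan ring closes by 5-exo-trig attack of the freed phenol oxygen on the protonated C=N carbon of 11 to give aminal 12, and loss of ammonia as ammonium aromatises it to 13; the stereocentre at C2 of 12 forms without control, as a racemate, and vanishes in this elimination. The regioselectivity needed, carbon delivered ortho and not para to oxygen, is enforced by the cyclic six-atom array CH2=C–N–O–C(ipso)=C(ortho), and since both ortho positions of the unsubstituted phenyl ring are equivalent only one product can arise. The chemoselectivity needed is that the ketone is consumed before strong acid and heat are applied, which the fast condensation of the α-effect amine at rt secures, so acid cyclodehydration of the o-benzyl ketone onto ring C (Bradsher type) should not compete, while aryl benzyl and methyl ethers tolerate MsOH in THF.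

**Step 6**
Reactants: 13 2-{5-(benzyloxy)-2-[4-(benzyloxy)benzyl]-3-methoxyphenyl}-1-benzofuran
Product: 16 3-[2-(2-hydroxyphenyl)ethyl]-4-(4-hydroxybenzyl)-5-methoxyphenol, via debenzylated benzofuran 14 (not isolated), via racemic dihydrobenzofuran 15 (not isolated)
Conditions: H2 (5 bar), Pd(OH)2/C, EtOH/AcOH, 50 °C
Reagents that add atoms: none
Why: Catalytic hydrogenation and hydrogenolysis, in which the two aryl benzyl ethers are cleaved first (14), the styrene-like C2=C3 bond is saturated (15), and the C2–O bond of 15, both benzylic to ring A and an aryl ether, is hydrogenolysed like a benzyl aryl ether, so one operation removes the temporary ring, brings both bridge carbons to CH2 and frees all three phenols with no stereocentre left.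

**Compound list**

1 | 1-(2-hydroxy-3-methoxyphenyl)ethan-1-one | CC(=O)c1cccc(OC)c1O | starting material
2 | potassium 3-acetyl-4-hydroxy-5-methoxyphenyl sulfate | CC(=O)c1cc(OS(=O)(=O)[O-])cc(OC)c1O.[K+] | intermediate
3 | 1-(2,5-dihydroxy-3-methoxyphenyl)ethan-1-one | CC(=O)c1cc(O)cc(OC)c1O | intermediate
4 | 1-[5-(benzyloxy)-2-hydroxy-3-methoxyphenyl]ethan-1-one | CC(=O)c1cc(OCc2ccccc2)cc(OC)c1O | intermediate
5 | 2-acetyl-4-(benzyloxy)-6-methoxyphenyl trifluoromethanesulfonate | CC(=O)c1cc(OCc2ccccc2)cc(OC)c1OS(=O)(=O)C(F)(F)F | intermediate
6 | 1-(benzyloxy)-4-(chloromethyl)benzene (4-benzyloxybenzyl chloride) | ClCc1ccc(OCc2ccccc2)cc1 | starting material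
7 | [4-(benzyloxy)benzyl]zinc chloride | Cl[Zn]Cc1ccc(OCc2ccccc2)cc1 | intermediate
8 | 1-[5-(benzyloxy)-2-[4-(benzyloxy)benzyl]-3-methoxyphenyl]ethan-1-one | CC(=O)c1cc(OCc2ccccc2)cc(OC)c1Cc1ccc(OCc2ccccc2)cc1 | intermediate
9 | O-phenylhydroxylamine hydrochloride | NOc1ccccc1.Cl | starting material
10 | O-phenyl oxime of 8 (E/Z not defined) | CC(=NOc1ccccc1)c1cc(OCc2ccccc2)cc(OC)c1Cc1ccc(OCc2ccccc2)cc1 | intermediate
11 | 2-{2-[5-(benzyloxy)-2-[4-(benzyloxy)benzyl]-3-methoxyphenyl]-2-iminoethyl}phenol | N=C(Cc1ccccc1O)c1cc(OCc2ccccc2)cc(OC)c1Cc1ccc(OCc2ccccc2)cc1 | intermediate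
12 | 2-{5-(benzyloxy)-2-[4-(benzyloxy)benzyl]-3-methoxyphenyl}-2,3-dihydro-1-benzofuran-2-amine (racemic) | NC1(Cc2ccccc2O1)c1cc(OCc2ccccc2)cc(OC)c1Cc1ccc(OCc2ccccc2)cc1 | intermediate
13 | 2-{5-(benzyloxy)-2-[4-(benzyloxy)benzyl]-3-methoxyphenyl}-1-benzofuran | COc1cc(OCc2ccccc2)cc(-c2cc3ccccc3o2)c1Cc1ccc(OCc2ccccc2)cc1 | intermediate
14 | 3-(1-benzofuran-2-yl)-4-(4-hydroxybenzyl)-5-methoxyphenol | COc1cc(O)cc(-c2cc3ccccc3o2)c1Cc1ccc(O)cc1 | intermediate
15 | 3-(2,3-dihydro-1-benzofuran-2-yl)-4-(4-hydroxybenzyl)-5-methoxyphenol (racemic) | COc1cc(O)cc(C2Cc3ccccc3O2)c1Cc1ccc(O)cc1 | intermediate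
16 | 3-[2-(2-hydroxyphenyl)ethyl]-4-(4-hydroxybenzyl)-5-methoxyphenol (CNP0289131.0) | COc1cc(O)cc(CCc2ccccc2O)c1Cc1ccc(O)cc1 | target

**Step count**

Total step count: 6.
Longest linear sequence: 6 steps (1, 3, 4, 5, 8, 13, 16). Compounds 6 and 9 enter as bought.

**Steps most likely to fail**

Step 5.
- Condensation at the ortho-substituted ketone may be sluggish.
- Heterolysis of the N–O bond may compete with the sigmatropic shift.
- The acid may cause migration or loss of the p-alkoxybenzyl group from its activated position on ring A.
- The fallback makes the same bond by metal catalysis under basic conditions; it sets out from 8 and comes back at 13.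
- The kinetic enolate of 8 (LDA, THF, −78 °C) is trapped with ClP(O)(OEt)2 to give the diethyl enol phosphate F1.
- More LDA in the same flask eliminates it to the terminal arylacetylene F2.
- Sonogashira coupling of F2 with 2-iodophenol (Oc1ccccc1I; PdCl2(PPh3)2, CuI, Et3N, DMF, 60 °C) should give the 2-alkynylphenol F3, which cyclises 5-endo-dig under the same conditions to 13.

Step 6.
- Saturation of the hindered C2=C3 bond, or cleavage of the cyclic benzylic C–O bond next to the ortho-substituted ring A, may stall on the catalyst surface.
- The fallback cleaves the C2–O bond first by electron transfer; it sets out from 13 and comes back at 16.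
- Lithium with catalytic 4,4'-di-tert-butylbiphenyl (THF, 0 °C, then water) should open the benzofuran reductively at C2–O and cleave both benzyl ethers.
- This gives the (E)-2-hydroxystilbene triol F4. The geometry follows from retention at the vinyl anion.
- The unhindered, acyclic double bond of F4 is then hydrogenated under mild conditions (H2, 1 bar, Pd/C, EtOH, rt) to 16.

Step 1.
- Conversion may be low, and the electron-rich phenolate may degrade oxidatively during the persulfate reaction.
- The fallback installs the oxygen by sterically controlled C–H borylation; it sets out from 1 and comes back at 5.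
- Triflation of 1 (Tf2O, pyridine, CH2Cl2, 0 °C) gives the aryl triflate F5.
- Iridium-catalysed borylation ([Ir(OMe)(cod)]2, dtbpy, B2pin2, THF, 80 °C) should functionalise the only C–H without an ortho neighbour, giving the pinacol boronate F6.
- Oxidation (Oxone, acetone/water, rt) gives the phenol F7.
- O-benzylation (BnBr, K2CO3, acetone) gives 5.

**Further compounds**

F1 | step 5 | diethyl 1-{5-(benzyloxy)-2-[4-(benzyloxy)benzyl]-3-methoxyphenyl}ethenyl phosphate | C=C(OP(=O)(OCC)OCC)c1cc(OCc2ccccc2)cc(OC)c1Cc1ccc(OCc2ccccc2)cc1
F2 | step 5 | 5-(benzyloxy)-2-[4-(benzyloxy)benzyl]-1-ethynyl-3-methoxybenzene | C#Cc1cc(OCc2ccccc2)cc(OC)c1Cc1ccc(OCc2ccccc2)cc1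
F3 | step 5 | 2-({5-(benzyloxy)-2-[4-(benzyloxy)benzyl]-3-methoxyphenyl}ethynyl)phenol | Oc1ccccc1C#Cc1cc(OCc2ccccc2)cc(OC)c1Cc1ccc(OCc2ccccc2)cc1
F4 | step 6 | 4-(4-hydroxybenzyl)-3-[(E)-2-(2-hydroxyphenyl)ethenyl]-5-methoxyphenol | COc1cc(O)cc(/C=C/c2ccccc2O)c1Cc1ccc(O)cc1
F5 | step 1 | 2-acetyl-6-methoxyphenyl trifluoromethanesulfonate | CC(=O)c1cccc(OC)c1OS(=O)(=O)C(F)(F)F
F6 | step 1 | 2-acetyl-6-methoxy-4-(4,4,5,5-tetramethyl-1,3,2-dioxaborolan-2-yl)phenyl trifluoromethanesulfonate | CC(=O)c1cc(B2OC(C)(C)C(C)(C)O2)cc(OC)c1OS(=O)(=O)C(F)(F)F
F7 | step 1 | 2-acetyl-4-hydroxy-6-methoxyphenyl trifluoromethanesulfonate | CC(=O)c1cc(O)cc(OC)c1OS(=O)(=O)C(F)(F)F
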